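A direct plan would buy both benzene rings and close ring C between them.
2-(3-Bromo-4-methoxyphenyl)acetic acid A1 would be oxygenated at C5 to the phenol A2; A2 would acylate benzene-1,3,5-triol A3 and a one-carbon unit would close the pyranone to the bromo-isoflavone A4; a Suzuki–Miyaura coupling would add the diene last.
Its weakest point would be the arene C–H oxygenation A1 → A2: a whole step for one oxygen atom, by acid/peroxide chemistry without close precedent, which would have to avoid the positions activated by the CH2CO2H group and stop before over-oxidation, while every later step depends on it.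
The second would be the last-step cross-coupling of a polymerization- and protodeboronation-prone dienylboron reagent with the hindered bromide A4, run on the most precious material in the presence of three phenoxides.
Both would come from forcing the OH/OMe/diene pattern onto a purchased benzene ring, with bromine carried only as a placeholder.

Plan of the new route
Ring B is not bought but made last from a 2-pyranone: the retrosynthesis cuts C1'–C2' (aldol) and C3–C1', then O1–C2 of ring C, and arrives at pyranone 7 and enaminone 10.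
Enabling feature: around ring B, C2'(H), C3'(OH), C4'(OMe), C5'(diene), C6'(H) and C1'(chromone) are the 6-methyl carbon, C6 (with its ring oxygen), C5–OMe, C4, C3 and the carbonyl carbon C2 of a 5-methoxy-6-methyl-4-dienyl-2-pyranone.
Order of rings: A (bought), C (closed when the enaminone is joined to the activated pyranone), B (last, by opening of the pyrylium ring and aldol closure).
No arene oxidation occurs: the 4'-OMe is bought in 1 and the 3'-OH is the pyranone ring oxygen (or the hydroxide that replaces it).
The diene is coupled in step 4 to a six-carbon pyranone, not to the isoflavone.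

Key step: step 8

Remark on the chemistry: 1, 5 and 8 are taken as catalogue compounds; the 5- and 7-hydroxyls are masked as silyl ethers only from step 5 to the basic stage of step 8.

Step 1
Reactants: 1 methyl 4-methoxy-3-oxobutanoate
Product: 3 4-hydroxy-5-methoxy-6-methyl-2H-pyran-2-one, via methyl 4-methoxy-3,5-dioxohexanoate 2 (not isolated)
Conditions: LiN(i-Pr)2 (2.2 equiv), THF, −78 → 0 °C; MeC(O)N(OMe)Me (1.0 equiv), −78 → 0 °C; aq HCl; then DBU (1.1 equiv), PhMe, 110 °C; aq HCl
Reagents that add atoms: N-methoxy-N-methylacetamide, CC(=O)N(C)OC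
Why: Claisen-type γ-acylation of the acetoacetate dianion (the γ-carbanion is the more reactive site and the N-methoxy-N-methylamide stops at the ketone) should give the 3,5-diketo ester, whose C5 enol oxygen lactonizes onto the ester, as in the classical synthesis of 4-hydroxy-6-methyl-2-pyranones.

Step 2
Reactants: 3 4-hydroxy-5-methoxy-6-methyl-2H-pyran-2-one
Product: 4 5-methoxy-6-methyl-2-oxo-2H-pyran-4-yl 4-methylbenzenesulfonate
Conditions: TsCl (1.1 equiv), Et3N (1.5 equiv), CH2Cl2, 0 → 25 °C
Reagents that add atoms: 4-methylbenzenesulfonyl chloride, Cc1ccc(cc1)S(=O)(=O)Cl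
Why: O-sulfonylation of the vinylogous acid at its 4-hydroxyl is the standard way to turn 4-hydroxy-2-pyranones into cross-coupling electrophiles.

Step 3
Reactants: 5 2-methylbut-1-en-3-yne
Product: 6 (E)-4,4,5,5-tetramethyl-2-(3-methylbuta-1,3-dien-1-yl)-1,3,2-dioxaborolane
Conditions: HBpin (1.0 equiv), 5 (1.5 equiv), Cp2Zr(H)Cl (5 mol%), Et3N (5 mol%), neat, sealed, 40 °C
Reagents that add atoms: pinacolborane (4,4,5,5-tetramethyl-1,3,2-dioxaborolane), CC1(C)OBOC1(C)C
Why: Cp2Zr(H)Cl-catalysed syn-hydroboration of the terminal alkyne, which reacts before the 1,1-disubstituted alkene, should put boron on the terminal carbon and fix the E geometry.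

Step 4
Reactants: 4 5-methoxy-6-methyl-2-oxo-2H-pyran-4-yl 4-methylbenzenesulfonate; 6 (E)-4,4,5,5-tetramethyl-2-(3-methylbuta-1,3-dien-1-yl)-1,3,2-dioxaborolane
Product: 7 5-methoxy-6-methyl-4-[(1E)-3-methylbuta-1,3-dien-1-yl]-2H-pyran-2-one
Conditions: 6 (1.3 equiv), Pd(OAc)2 (3 mol%), SPhos (6 mol%), K3PO4 (2 equiv), THF/H2O 10:1, degassed, 45 °C
Reagents that add atoms: none
Why: Suzuki–Miyaura coupling of the 4-tosyloxy-2-pyranone (a vinylogous enol sulfonate) with the alkenylboronate should go with retention of the E geometry, and the mild phosphate base should spare the lactone.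

Step 5
Reactants: 8 1-(2,4,6-trihydroxyphenyl)ethan-1-one
Product: 9 1-{2,4-bis[(tert-butyldimethylsilyl)oxy]-6-hydroxyphenyl}ethan-1-one
Conditions: TBSCl (2.1 equiv), imidazole (4 equiv), DMF, 0 → 25 °C
Reagents that add atoms: tert-butyl(chloro)dimethylsilane, CC(C)(C)[Si](C)(C)Cl
Why: Silylation should take the para and one ortho hydroxyl, while the second ortho hydroxyl, held in the hydrogen bond to the ketone, stays free and later becomes O1.

Step 6
Reactants: 9 1-{2,4-bis[(tert-butyldimethylsilyl)oxy]-6-hydroxyphenyl}ethan-1-one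
Product: 10 (2E)-1-{2,4-bis[(tert-butyldimethylsilyl)oxy]-6-hydroxyphenyl}-3-(dimethylamino)prop-2-en-1-one
Conditions: Me2NCH(OMe)2 (2 equiv), PhMe, 80 °C
Reagents that add atoms: N,N-dimethylformamide dimethyl acetal, COC(OC)N(C)C
Why: Condensation of the methyl ketone with the amide acetal should give the (E)-enaminone, the usual C2–C3 building block of chromones.

Step 7
Reactants: 7 5-methoxy-6-methyl-4-[(1E)-3-methylbuta-1,3-dien-1-yl]-2H-pyran-2-one
Product: 11 2-ethoxy-5-methoxy-6-methyl-4-[(1E)-3-methylbuta-1,3-dien-1-yl]pyrylium tetrafluoroborate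
Conditions: Et3OBF4 (1.05 equiv), CH2Cl2, 25 °C, under N2; precipitation with dry Et2O
Reagents that add atoms: triethyloxonium tetrafluoroborate, CC[O+](CC)CC.F[B-](F)(F)F
Why: O-alkylation of the 2-pyranone carbonyl by a trialkyloxonium salt should give the aromatic 2-alkoxypyrylium salt, a known reaction of 2-pyranones and coumarins; ethyl is chosen over methyl so that later nucleophiles add at C2 and do not dealkylate, and the diene, once conjugated with the cation, is protected against acid.

Step 8
Reactants: 11 2-ethoxy-5-methoxy-6-methyl-4-[(1E)-3-methylbuta-1,3-dien-1-yl]pyrylium tetrafluoroborate; 10 (2E)-1-{2,4-bis[(tert-butyldimethylsilyl)oxy]-6-hydroxyphenyl}-3-(dimethylamino)prop-2-en-1-one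
Product: 13 5,7-dihydroxy-3-{3-hydroxy-4-methoxy-5-[(1E)-3-methylbuta-1,3-dien-1-yl]phenyl}-4H-chromen-4-one, via chromon-3-ylpyrylium salt 12 (not isolated)
Conditions: 10 (1.05 equiv), AcOH (2 equiv), CH2Cl2, 0 → 25 °C; wash with cold 0.5 M aq HBF4; then K2CO3 (5 equiv), THF/MeOH/H2O 2:1:1, 25 → 60 °C; AcOH to pH 5
Reagents that add atoms: water, O (as hydroxide; it supplies the 3'-oxygen if it enters at C6 of the pyrylium ring, otherwise the ring oxygen is kept)
Why: Proposed new method: the enaminone carbon (future C3) should add to C2 of 11, the only ring carbon with a leaving group, ethanol is lost with return to a pyrylium, and the free ortho-hydroxyl closes ring C by 6-endo-trig addition–elimination at the aminovinyl carbon with loss of dimethylamine (held as its acetate and washed out before base), which is the vinylogous counterpart of the Vilsmeier formylation of such enaminones to 3-formylchromones and of the known replacement of the alkoxy group of 2-alkoxypyrylium salts by carbon nucleophiles. In aqueous carbonate 12 should form the pseudobase, the 2H-pyran opens electrocyclically to the (Z)-2-ene-1,5-dione, and the acetyl methyl carbon closes ring B by 6-exo-trig aldol condensation on the chromon-3-yl ketone, then dehydration and enolization give the phenol, the classical conversion of 2-methylpyrylium salts into phenols; the silyl ethers fall off in the same medium. The 6-methyl carbon becomes C2', C6 with its oxygen becomes C3'–OH, C5–OMe becomes C4'–OMe, C4 with the diene becomes C5' and C2 becomes C1', so the pattern of ring B is fixed by construction, no stereocentre is formed, and the E diene geometry set in step 3 is the thermodynamic one and is kept. Three selectivities are needed: C-attack at C2 of 11 and not at C4, C6 or the diene terminus (those adducts cannot rearomatize and should revert); a single aldol mode (only one enolizable methyl sits 1,5 to a ketone, so only one six-membered ring can form); and survival of the chromone in base, which the 5- and 7-phenoxides freed by desilylation should secure by deactivating C2 and C4.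

Compound list
1 | methyl 4-methoxy-3-oxobutanoate | COCC(=O)CC(=O)OC | starting material
2 | methyl 4-methoxy-3,5-dioxohexanoate | COC(=O)CC(=O)C(OC)C(C)=O | intermediate
3 | 4-hydroxy-5-methoxy-6-methyl-2H-pyran-2-one | Cc1oc(=O)cc(O)c1OC | intermediate
4 | 5-methoxy-6-methyl-2-oxo-2H-pyran-4-yl 4-methylbenzenesulfonate | Cc1ccc(cc1)S(=O)(=O)Oc1cc(=O)oc(C)c1OC | intermediate
5 | 2-methylbut-1-en-3-yne | C=C(C)C#C | starting material
6 | (E)-4,4,5,5-tetramethyl-2-(3-methylbuta-1,3-dien-1-yl)-1,3,2-dioxaborolane | C=C(C)/C=C/B1OC(C)(C)C(C)(C)O1 | intermediate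
7 | 5-methoxy-6-methyl-4-[(1E)-3-methylbuta-1,3-dien-1-yl]-2H-pyran-2-one | C=C(C)/C=C/c1cc(=O)oc(C)c1OC | intermediate
8 | 1-(2,4,6-trihydroxyphenyl)ethan-1-one | CC(=O)c1c(O)cc(O)cc1O | starting material
9 | 1-{2,4-bis[(tert-butyldimethylsilyl)oxy]-6-hydroxyphenyl}ethan-1-one | CC(=O)c1c(O)cc(O[Si](C)(C)C(C)(C)C)cc1O[Si](C)(C)C(C)(C)C | intermediate
10 | (2E)-1-{2,4-bis[(tert-butyldimethylsilyl)oxy]-6-hydroxyphenyl}-3-(dimethylamino)prop-2-en-1-one | CN(C)/C=C/C(=O)c1c(O)cc(O[Si](C)(C)C(C)(C)C)cc1O[Si](C)(C)C(C)(C)C | intermediate
11 | 2-ethoxy-5-methoxy-6-methyl-4-[(1E)-3-methylbuta-1,3-dien-1-yl]pyrylium tetrafluoroborate | CCOc1cc(/C=C/C(C)=C)c(OC)c(C)[o+]1.F[B-](F)(F)F | intermediate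
12 | 5,7-bis[(tert-butyldimethylsilyl)oxy]-3-{5-methoxy-6-methyl-4-[(1E)-3-methylbuta-1,3-dien-1-yl]pyrylium-2-yl}-4H-chromen-4-one tetrafluoroborate | C=C(C)/C=C/c1cc(-c2coc3cc(O[Si](C)(C)C(C)(C)C)cc(O[Si](C)(C)C(C)(C)C)c3c2=O)[o+]c(C)c1OC.F[B-](F)(F)F | intermediate
13 | 5,7-dihydroxy-3-{3-hydroxy-4-methoxy-5-[(1E)-3-methylbuta-1,3-dien-1-yl]phenyl}-4H-chromen-4-one | C=C(C)/C=C/c1cc(-c2coc3cc(O)cc(O)c3c2=O)cc(O)c1OC | target

Total step count: 8. Longest linear sequence: 5 steps (steps 1, 2, 4, 7 and 8).

Steps most likely to fail

First, step 8, which bears the label. The enaminone may add to the cation at the wrong position or add reversibly without substitution. Liberated amine may open the pyrylium ring. In base, the open-chain dione may be diverted before ring B closes, either by hydroxide attack at chromone C2 with loss of that carbon or by attack of its own enolate on chromone C2. The fallback inverts the polarity of the union and uses known reaction types. It sets out from 10 and 7. Iodine-induced cyclization of 10 (I2, CHCl3) would give 5,7-bis[(tert-butyldimethylsilyl)oxy]-3-iodo-4H-chromen-4-one F1. Iodine–magnesium exchange (i-PrMgCl·LiCl, THF, −40 °C) would give the chromon-3-ylmagnesium chloride F2. F2 would be added to the lactone carbonyl of 7 and the adduct ionized with HBF4, as in the known preparation of 2-substituted pyrylium salts from 2-pyranones and Grignard reagents. The route is rejoined at 12, with no amine present, and continues with the basic stage of step 8.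

Second, step 7. O-alkylation of the pyranone may be slow, the salt may hydrolyse back to 7 with traces of water, or the diene may oligomerize under the cationic conditions. The fallback activates through sulfur and sets out from 7. Thionation with Lawesson's reagent (2,4-bis(4-methoxyphenyl)-1,3,2,4-dithiadiphosphetane 2,4-disulfide; PhMe, 80 °C) would give 5-methoxy-6-methyl-4-[(1E)-3-methylbuta-1,3-dien-1-yl]-2H-pyran-2-thione F3. The far more nucleophilic sulfur would then be methylated (Me3OBF4, CH2Cl2, 0 → 25 °C) to 5-methoxy-6-methyl-4-[(1E)-3-methylbuta-1,3-dien-1-yl]-2-(methylsulfanyl)pyrylium tetrafluoroborate F4. F4 would take the place of 11 in the first stage of step 8, with methanethiol as leaving group, and the route is rejoined at 12.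

Third, step 4. The dienylboronate may protodeboronate or polymerize, the aqueous base may open the lactone, and oxidative addition into the tosylate next to the methoxy group may be slow. The fallback avoids boron and aqueous base and sets out from 4 and 5. Sonogashira coupling (PdCl2(PPh3)2, CuI, i-Pr2NH, THF, 25 °C) would give 5-methoxy-6-methyl-4-(3-methylbut-3-en-1-yn-1-yl)-2H-pyran-2-one F5. Ruthenium-catalysed trans-hydrosilylation ([Cp*Ru(MeCN)3]PF6, (EtO)3SiH, CH2Cl2, 0 °C) would give 5-methoxy-6-methyl-4-[(1Z)-3-methyl-1-(triethoxysilyl)buta-1,3-dien-1-yl]-2H-pyran-2-one F6, drawn with silicon next to the pyranone; the regioisomer would serve equally. Protodesilylation with retention (Bu4NF, CuI, THF) would give the E diene, and the route is rejoined at 7.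

Further compounds
F1 | step 8 | 5,7-bis[(tert-butyldimethylsilyl)oxy]-3-iodo-4H-chromen-4-one | O=c1c(I)coc2cc(O[Si](C)(C)C(C)(C)C)cc(O[Si](C)(C)C(C)(C)C)c12
F2 | step 8 | {5,7-bis[(tert-butyldimethylsilyl)oxy]-4-oxo-4H-chromen-3-yl}magnesium chloride | O=c1c([Mg]Cl)coc2cc(O[Si](C)(C)C(C)(C)C)cc(O[Si](C)(C)C(C)(C)C)c12
F3 | step 7 | 5-methoxy-6-methyl-4-[(1E)-3-methylbuta-1,3-dien-1-yl]-2H-pyran-2-thione | C=C(C)/C=C/c1cc(=S)oc(C)c1OC
F4 | step 7 | 5-methoxy-6-methyl-4-[(1E)-3-methylbuta-1,3-dien-1-yl]-2-(methylsulfanyl)pyrylium tetrafluoroborate | C=C(C)/C=C/c1cc(SC)[o+]c(C)c1OC.F[B-](F)(F)F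
F5 | step 4 | 5-methoxy-6-methyl-4-(3-methylbut-3-en-1-yn-1-yl)-2H-pyran-2-one | C=C(C)C#Cc1cc(=O)oc(C)c1OC
F6 | step 4 | 5-methoxy-6-methyl-4-[(1Z)-3-methyl-1-(triethoxysilyl)buta-1,3-dien-1-yl]-2H-pyran-2-one | C=C(C)/C=C(\[Si](OCC)(OCC)OCC)c1cc(=O)oc(C)c1OC
A1 | direct plan | 2-(3-bromo-4-methoxyphenyl)acetic acid | COc1ccc(CC(=O)O)cc1Br
A2 | direct plan | 2-(3-bromo-5-hydroxy-4-methoxyphenyl)acetic acid | COc1c(O)cc(CC(=O)O)cc1Br
A3 | direct plan | benzene-1,3,5-triol | Oc1cc(O)cc(O)c1
A4 | direct plan | 3-(3-bromo-5-hydroxy-4-methoxyphenyl)-5,7-dihydroxy-4H-chromen-4-one | COc1c(O)cc(-c2coc3cc(O)cc(O)c3c2=O)cc1Br
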